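**Retrosynthetic overview**
- The quinone comes last, by oxidation of a ring B phenol (free OH ortho to the chroman, para position unsubstituted); ring A carries no free OH and stays intact.
- The pyran ring is the only ring built: the O1–C2 bond is closed by an enantioselective anti-Markovnikov (6-endo) hydroetherification of a 2-(2-arylallyl)phenol, which also sets C3.
- The C4–C4a bond comes from an aromatic Claisen rearrangement of an aryl 2-arylallyl ether.
- The C3–C1' bond comes from a Negishi coupling of a 2-bromoallyl aryl ether with an ortho-metalated, MOM-protected 2,3-dimethoxyphenol.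
- Rings A and B are bought as 3,4-dimethoxyphenol and 2,3-dimethoxyphenol; the three-carbon unit is 2,3-dibromopropene.

Assumption: the target is 3S (CIP analysis of the given SMILES), and the antipode of thiol T that delivers 3S is fixed by one screen of both antipodes.

Thiol T (proposed chiral H-atom donor): enantiopure 2-sulfanylbenzoyl-Pro-Aib-Phe-NMe2 (Pro and Phe of opposite configuration; hand of T not drawn), SMILES O=C(c1ccccc1S)N1CCCC1C(=O)NC(C)(C)C(=O)NC(Cc1ccccc1)C(=O)N(C)C.

**Route**

Step 1
Reactants: 1 3,4-dimethoxyphenol; 2 2,3-dibromopropene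
Product: 3 4-[(2-bromoprop-2-en-1-yl)oxy]-1,2-dimethoxybenzene
Conditions: K2CO3, acetone, reflux
Reagents that add atoms: none
Why: Williamson ether synthesis; only the allylic C–Br of 2 is SN2-active, so the vinylic bromide is kept for the later coupling.

Step 2
Reactants: 4 2,3-dimethoxyphenol
Product: 5 1,2-dimethoxy-3-(methoxymethoxy)benzene
Conditions: MOMCl, K2CO3, acetone, 0 °C to rt
Reagents that add atoms: chloromethyl methyl ether, COCCl
Why: O-alkylation of the phenol gives the MOM acetal, which masks the ring B hydroxyl and serves as the directing group for ortho-lithiation.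

Step 3
Reactants: 5 1,2-dimethoxy-3-(methoxymethoxy)benzene; 3 4-[(2-bromoprop-2-en-1-yl)oxy]-1,2-dimethoxybenzene
Product: 8 1-[3-(3,4-dimethoxyphenoxy)prop-1-en-2-yl]-3,4-dimethoxy-2-(methoxymethoxy)benzene, via aryllithium 6 (not isolated), via arylzinc chloride 7 (not isolated)
Conditions: n-BuLi, TMEDA, THF, 0 °C; ZnCl2, 0 °C to rt; then 3, Pd(OAc)2 (2 mol%), SPhos (4 mol%), 50 °C
Reagents that add atoms: none
Why: Directed ortho-metalation occurs at the only position ortho to OMOM (a stronger director than OMe), and Li-to-Zn transmetalation followed by Negishi coupling with the vinyl bromide gives the 1,1-disubstituted alkene while the mild zinc nucleophile leaves the allylic aryl ether alone.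

Step 4
Reactants: 8 1-[3-(3,4-dimethoxyphenoxy)prop-1-en-2-yl]-3,4-dimethoxy-2-(methoxymethoxy)benzene
Product: 9 2-{2-[3,4-dimethoxy-2-(methoxymethoxy)phenyl]prop-2-en-1-yl}-4,5-dimethoxyphenol
Conditions: PhNEt2, 190 °C, sealed tube
Reagents that add atoms: none
Why: Aromatic Claisen rearrangement ([3,3]-sigmatropic shift then tautomerisation) delivers the 2-arylallyl group to the unhindered ortho carbon para to the 3-methoxy group rather than to the flanked carbon between the two oxygens, as the parent allyl 3,4-dimethoxyphenyl ether does.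

Step 5
Reactants: 9 2-{2-[3,4-dimethoxy-2-(methoxymethoxy)phenyl]prop-2-en-1-yl}-4,5-dimethoxyphenol
Product: 10 (3S)-3-[3,4-dimethoxy-2-(methoxymethoxy)phenyl]-6,7-dimethoxychromane
Conditions: 9-mesityl-3,6-di-tert-butyl-10-phenylacridinium tetrafluoroborate (2 mol%), thiol T (10 mol%), 2,6-lutidine (10 mol%), 450 nm LEDs, degassed DCE (0.02 M), −20 °C
Reagents that add atoms: none
Why: Proposed new method: the excited acridinium oxidises the electron-rich α-benzylstyrene unit of 9 to its radical cation; the tethered phenol oxygen attacks the terminal alkene carbon (anti-Markovnikov, 6-endo, the only mode that leaves the stabilised tertiary benzylic radical at C3), forming the O1–C2 bond and closing the pyran ring; after proton loss the planar C3 radical accepts a hydrogen atom from the aryl S–H of T (S–H weaker than the new benzylic C–H) held by peptide N–H hydrogen bonds to the chroman and MOM oxygens, so delivery to one face sets 3S; the thiyl radical is reduced by the acridine radical and reprotonated, closing both cycles. Closest known reaction type: the racemic acridinium/aryl-thiol anti-Markovnikov hydroetherification of alkenols with achiral H-atom donors, and separately face-selective hydrogen-atom transfer from peptide thiols to prochiral carbon radicals; their merger into an enantio-determining termination of a phenol hydroetherification has not been described.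

Step 6
Reactants: 10 (3S)-3-[3,4-dimethoxy-2-(methoxymethoxy)phenyl]-6,7-dimethoxychromane
Product: 11 6-[(3S)-6,7-dimethoxychroman-3-yl]-2,3-dimethoxyphenol
Conditions: HCl (1.25 M in MeOH), 40 °C
Reagents that add atoms: none
Why: Acid-catalysed transacetalisation removes the MOM group; the methyl ethers, the chroman and the non-acidic C3 stereocentre are untouched.

Step 7
Reactants: 11 6-[(3S)-6,7-dimethoxychroman-3-yl]-2,3-dimethoxyphenol
Product: 12 5-[(3S)-6,7-dimethoxychroman-3-yl]-2,3-dimethoxy-1,4-benzoquinone
Conditions: (KSO3)2NO (2.5 equiv), KH2PO4 buffer (pH 6), acetone/H2O, 0 °C to rt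
Reagents that add atoms: Fremy's salt (potassium nitrosodisulfonate), [K+].[K+].[O]N(S(=O)(=O)[O-])S(=O)(=O)[O-]
Why: Teuber oxidation converts a phenol with a free para position into the para-quinone via the phenoxyl radical; the nitroxyl reagent reacts only with the free phenol, so ring A is spared, and the near-neutral buffer prevents epimerisation of C3 through a quinone methide tautomer.

**Compound list**
1 | 3,4-dimethoxyphenol | COc1ccc(O)cc1OC | starting material
2 | 2,3-dibromopropene | BrCC(Br)=C | starting material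
3 | 4-[(2-bromoprop-2-en-1-yl)oxy]-1,2-dimethoxybenzene | COc1ccc(OCC(Br)=C)cc1OC | intermediate
4 | 2,3-dimethoxyphenol | COc1cccc(O)c1OC | starting material
5 | 1,2-dimethoxy-3-(methoxymethoxy)benzene | COCOc1cccc(OC)c1OC | intermediate
6 | [3,4-dimethoxy-2-(methoxymethoxy)phenyl]lithium (not isolated) | [Li]c1ccc(OC)c(OC)c1OCOC | intermediate
7 | chloro[3,4-dimethoxy-2-(methoxymethoxy)phenyl]zinc (not isolated) | Cl[Zn]c1ccc(OC)c(OC)c1OCOC | intermediate
8 | 1-[3-(3,4-dimethoxyphenoxy)prop-1-en-2-yl]-3,4-dimethoxy-2-(methoxymethoxy)benzene | C=C(COc1ccc(OC)c(OC)c1)c1ccc(OC)c(OC)c1OCOC | intermediate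
9 | 2-{2-[3,4-dimethoxy-2-(methoxymethoxy)phenyl]prop-2-en-1-yl}-4,5-dimethoxyphenol | C=C(Cc1cc(OC)c(OC)cc1O)c1ccc(OC)c(OC)c1OCOC | intermediate
10 | (3S)-3-[3,4-dimethoxy-2-(methoxymethoxy)phenyl]-6,7-dimethoxychromane | COCOc1c(OC)c(OC)ccc1[C@H]1COc2cc(OC)c(OC)cc2C1 | intermediate
11 | 6-[(3S)-6,7-dimethoxychroman-3-yl]-2,3-dimethoxyphenol | COc1ccc([C@H]2COc3cc(OC)c(OC)cc3C2)c(O)c1OC | intermediate
12 | 5-[(3S)-6,7-dimethoxychroman-3-yl]-2,3-dimethoxy-1,4-benzoquinone | COC1=C(OC)C(=O)C([C@H]2COc3cc(OC)c(OC)cc3C2)=CC1=O | target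

**Totals**
Total step count: 7. Longest linear sequence: 6 steps (steps 2, 3, 4, 5, 6, 7, or equally 1, 3, 4, 5, 6, 7).

**Three steps most likely to fail**

Step 5 (the proposed hydroetherification). The phenol ring may be oxidised in preference to the alkene, adventitious acid may give the Markovnikov 5-exo ether, or the hydrogen-atom transfer may be poorly face-selective. The fallback uses known chemistry, sets out from 9 and returns at 10. Asymmetric hydroboration of the 1,1-disubstituted aryl alkene with HBpin (2.5 equiv, the first equivalent capping the phenol as its boron ester; CoCl2 complex of a chiral iminopyridine–oxazoline ligand, NaBHEt3, THF, rt) gives 2-{(2S)-2-[3,4-dimethoxy-2-(methoxymethoxy)phenyl]-3-(4,4,5,5-tetramethyl-1,3,2-dioxaborolan-2-yl)propyl}-4,5-dimethoxyphenol F1. Oxidation with NaBO3·4H2O in THF/H2O, with retention, gives 2-{(2S)-2-[3,4-dimethoxy-2-(methoxymethoxy)phenyl]-3-hydroxypropyl}-4,5-dimethoxyphenol F2. Mitsunobu closure of the phenol onto the primary alcohol (PPh3, DIAD, THF, 0 °C) does not touch the stereocentre and gives 10.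

Step 4 (Claisen rearrangement). Some rearrangement to the flanked ortho carbon, or thermal addition of the new phenol to the electron-rich alkene, could erode the yield. The fallback fixes the regiochemistry by halogenation instead of a sigmatropic shift; it sets out from 1 (using 2 and the arylzinc 7 of step 3) and returns at 9. NBS in CH2Cl2 at 0 °C brominates 1 para to the 3-methoxy group to give 2-bromo-4,5-dimethoxyphenol F3. TBSCl and imidazole in DMF give (2-bromo-4,5-dimethoxyphenoxy)(tert-butyl)dimethylsilane F4. Grignard formation (Mg, THF) and CuI-catalysed SN2' allylation with 2 give tert-butyl[2-(2-bromoprop-2-en-1-yl)-4,5-dimethoxyphenoxy]dimethylsilane F5. Negishi coupling of F5 with 7 (Pd(OAc)2, SPhos, THF, 50 °C) gives tert-butyl(2-{2-[3,4-dimethoxy-2-(methoxymethoxy)phenyl]prop-2-en-1-yl}-4,5-dimethoxyphenoxy)dimethylsilane F6. TBAF in THF then frees the phenol 9 with the MOM group intact.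

Step 3 (ortho-metalation and Negishi coupling). Palladium may ionise the allylic aryl ether of 3, or the ortho-substituted arylzinc may couple slowly. The fallback builds the same alkene by acylation and olefination; it sets out from 1 and 5 (lithiated to 6 as in step 3) and returns at 8. Alkylation of 1 with 2-chloro-N-methoxy-N-methylacetamide (K2CO3, KI, acetone) gives 2-(3,4-dimethoxyphenoxy)-N-methoxy-N-methylacetamide F7. Addition of 6 at −78 °C gives 2-(3,4-dimethoxyphenoxy)-1-[3,4-dimethoxy-2-(methoxymethoxy)phenyl]ethan-1-one F8. Wittig methylenation (Ph3PCH3Br, KOtBu, THF, 0 °C) gives 8.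

**Further compounds**
F1 | step 5 | 2-{(2S)-2-[3,4-dimethoxy-2-(methoxymethoxy)phenyl]-3-(4,4,5,5-tetramethyl-1,3,2-dioxaborolan-2-yl)propyl}-4,5-dimethoxyphenol | COCOc1c(OC)c(OC)ccc1[C@@H](CB1OC(C)(C)C(C)(C)O1)Cc1cc(OC)c(OC)cc1O
F2 | step 5 | 2-{(2S)-2-[3,4-dimethoxy-2-(methoxymethoxy)phenyl]-3-hydroxypropyl}-4,5-dimethoxyphenol | COCOc1c(OC)c(OC)ccc1[C@@H](CO)Cc1cc(OC)c(OC)cc1O
F3 | step 4 | 2-bromo-4,5-dimethoxyphenol | COc1cc(O)c(Br)cc1OC
F4 | step 4 | (2-bromo-4,5-dimethoxyphenoxy)(tert-butyl)dimethylsilane | COc1cc(O[Si](C)(C)C(C)(C)C)c(Br)cc1OC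
F5 | step 4 | tert-butyl[2-(2-bromoprop-2-en-1-yl)-4,5-dimethoxyphenoxy]dimethylsilane | COc1cc(O[Si](C)(C)C(C)(C)C)c(CC(Br)=C)cc1OC
F6 | step 4 | tert-butyl(2-{2-[3,4-dimethoxy-2-(methoxymethoxy)phenyl]prop-2-en-1-yl}-4,5-dimethoxyphenoxy)dimethylsilane | C=C(Cc1cc(OC)c(OC)cc1O[Si](C)(C)C(C)(C)C)c1ccc(OC)c(OC)c1OCOC
F7 | step 3 | 2-(3,4-dimethoxyphenoxy)-N-methoxy-N-methylacetamide | COc1ccc(OCC(=O)N(C)OC)cc1OC
F8 | step 3 | 2-(3,4-dimethoxyphenoxy)-1-[3,4-dimethoxy-2-(methoxymethoxy)phenyl]ethan-1-one | COCOc1c(OC)c(OC)ccc1C(=O)COc1ccc(OC)c(OC)c1
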